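**Retrosynthetic overview**

1. The oxolane of the target is numbered O1, C2 (aryl), C3 (CH2OH), C4 (carbinol side chain), C5 (H2). The last C–C bond made is carbinol carbon–aryl, by chelation-controlled aryl Grignard addition to a lactol. That lactol comes from a γ-lactone tying the C3 CH2O oxygen to the C4 side-chain carbon (a cis-fused 3,7-dioxabicyclo[3.3.0]octan-2-one).
2. Key disconnection: O1–C2 and C5–C4 together. O1=C5H2 leaves as one molecule of formaldehyde, and C2–C3–C4 remains as a cyclopropane fused to the lactone. Forward, this is a Lewis acid (3+2) annulation.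
3. Enabling feature: C2 bears an electron-rich 4-oxygenated aryl ring (cation-stabilising donor) and C4 bears a carbon that can stand at carbonyl level (acceptor), 1,3 to each other across C3. The C2–C4 bond of the cyclopropane is therefore a donor–acceptor bond, and the cis C3/C4 relationship of the target is the ring fusion of the temporary lactone.
4. The cyclopropane lactone comes from a Z-cinnamyl diazoacetate by enantioselective intramolecular cyclopropanation. This is the only catalyst-controlled stereo step; C2, C4 and the carbinol centre are relayed from C3. The Z-allylic alcohol comes from silyl-protected vanillin.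
5. Ring order: cyclopropane and γ-lactone together, then the oxolane (key step), then the lactone (temporary ring) is opened again via lactol and Grignard addition. Both phenols travel as TBS ethers.

Key step: step 5

Remark: Rh2(5S-MEPY)4 is assumed to give the (1R,5S) ring fusion with this Z-allyl diazoacetate as with the parent substrate class (otherwise the 5R catalyst is used, nothing else changes); 1 is taken as a catalogue silyl ether of vanillin.

**Route**

Step 1
Reactants: 1 4-(tert-butyldimethylsilyloxy)-3-methoxybenzaldehyde (O-TBS-vanillin)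
Product: 2 methyl (2Z)-3-[4-(tert-butyldimethylsilyloxy)-3-methoxyphenyl]prop-2-enoate
Conditions: (CF3CH2O)2P(O)CH2CO2Me, KN(SiMe3)2, 18-crown-6, THF, −78 °C
Reagents that add atoms: methyl bis(2,2,2-trifluoroethyl)phosphonoacetate, COC(=O)CP(=O)(OCC(F)(F)F)OCC(F)(F)F
Why: Still–Gennari olefination, in which the electron-poor trifluoroethyl phosphonate and the crown-sequestered potassium ion make the oxaphosphetane collapse faster than it equilibrates, so the kinetic Z-enoate should form (no stereocentre; any E isomer is removed by chromatography).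

Step 2
Reactants: 2 methyl (2Z)-3-[4-(tert-butyldimethylsilyloxy)-3-methoxyphenyl]prop-2-enoate
Product: 3 (2Z)-3-[4-(tert-butyldimethylsilyloxy)-3-methoxyphenyl]prop-2-en-1-ol
Conditions: i-Bu2AlH (2.5 equiv), CH2Cl2, −78 °C; Rochelle salt work-up
Reagents that add atoms: none
Why: 1,2-reduction of the ester by two hydride transfers from i-Bu2AlH at low temperature, which should touch neither the Z alkene nor the aryl silyl ether.

Step 3
Reactants: 3 (2Z)-3-[4-(tert-butyldimethylsilyloxy)-3-methoxyphenyl]prop-2-en-1-ol
Product: 4 (2Z)-3-[4-(tert-butyldimethylsilyloxy)-3-methoxyphenyl]prop-2-en-1-yl diazoacetate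
Conditions: TsNHN=CHCOCl, PhNMe2, CH2Cl2, 0 °C; then Et3N, 0 °C → rt
Reagents that add atoms: glyoxylic acid chloride p-toluenesulfonylhydrazone, Cc1ccc(cc1)S(=O)(=O)NN=CC(=O)Cl
Why: Esterification by the acid chloride followed by triethylamine-induced loss of p-toluenesulfinate from the tosylhydrazone (Bamford–Stevens-type fragmentation) should give the diazoacetate under conditions mild enough to keep the Z-cinnamyl system intact.

Step 4
Reactants: 4 (2Z)-3-[4-(tert-butyldimethylsilyloxy)-3-methoxyphenyl]prop-2-en-1-yl diazoacetate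
Product: 5 (1R,5S,6R)-6-[4-(tert-butyldimethylsilyloxy)-3-methoxyphenyl]-3-oxabicyclo[3.1.0]hexan-2-one (aryl endo, cis to the lactone ring; the three cyclopropane hydrogens all cis)
Conditions: Rh2(5S-MEPY)4 (1 mol %), CH2Cl2, reflux, slow addition of 4
Reagents that add atoms: none
Why: Intramolecular cyclopropanation of an allylic diazoacetate through a chiral dirhodium carboxamidate carbene, in which the concerted addition keeps the Z geometry (aryl, CH2O and C=O all-cis, aryl endo) and the ligand pocket selects the alkene face and so sets C1, C5 and C6 together, Z-disubstituted allyl diazoacetates being the substrate class in which this catalyst is most enantioselective.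

Step 5
Reactants: 5 (1R,5S,6R)-6-[4-(tert-butyldimethylsilyloxy)-3-methoxyphenyl]-3-oxabicyclo[3.1.0]hexan-2-one
Product: 6 (1S,5S,6R)-6-[4-(tert-butyldimethylsilyloxy)-3-methoxyphenyl]-3,7-dioxabicyclo[3.3.0]octan-2-one (cis-fused; aryl exo, trans to the C5–C4 bond)
Conditions: (CH2O)n (5 equiv), Sc(OTf)3 (20 mol %), 4 Å MS, CH2Cl2, −20 °C → rt
Reagents that add atoms: formaldehyde (charged as paraformaldehyde), C=O
Why: Proposed new method: Sc(OTf)3 binds the lactone carbonyl and polarises the cyclopropane bond C1–C6 of 5, the only bond joining the donor carbon (4-silyloxyaryl on C6) to the acceptor carbon (C1) and the one that overlaps with the carbonyl π* in this bicycle; formaldehyde oxygen attacks C6 from the rear as that bond breaks, and the scandium enolate at C1 then adds to the resulting O-alkyl oxocarbenium carbon to make C1–C8 of 6. The closest known reaction type is the Lewis acid-catalysed (3+2) annulation of 2-arylcyclopropane-1,1-diesters with aldehydes, which runs with inversion at the donor carbon; new here are the single lactone acceptor and formaldehyde as the partner. The O–C6 bond is made intermolecularly and the oxolane is then closed by a 5-(enolexo)-endo-trig aldol-type attack of the enolate on the oxocarbenium ion. C5 is not touched and relays its configuration: C1 can only be bonded on the face that keeps the two five-membered rings cis-fused, and C6 is inverted, which turns the endo aryl group of 5 into the exo aryl group of 6 (trans to the C5 substituent). Should the bond ionise first to a 4-silyloxybenzyl cation, closure onto the convex face of the bicycle is expected to give the same exo isomer, so both pathways should converge. The step needs cleavage of C1–C6 rather than C5–C6 (secured by the placement of donor and acceptor) and annulation rather than proton loss from the opened dipole or hydroxymethylation of the arene (favoured by excess formaldehyde, low temperature and a catalytic non-protic Lewis acid).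

Step 6
Reactants: 6 (1S,5S,6R)-6-[4-(tert-butyldimethylsilyloxy)-3-methoxyphenyl]-3,7-dioxabicyclo[3.3.0]octan-2-one
Product: 7 (1S,5S,6R)-6-[4-(tert-butyldimethylsilyloxy)-3-methoxyphenyl]-3,7-dioxabicyclo[3.3.0]octan-2-ol (lactol, both anomers)
Conditions: i-Bu2AlH (1.1 equiv), CH2Cl2, −78 °C; Rochelle salt work-up
Reagents that add atoms: none
Why: Partial reduction of a γ-lactone to the lactol, the aluminium hemiacetal being stable at −78 °C and collapsing only on work-up, so the three ring stereocentres stay untouched and the new anomeric centre (a mixture) is consumed in step 8.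

Step 7
Reactants: 8 4-bromo-2-methoxyphenol
Product: 9 (4-bromo-2-methoxyphenoxy)(tert-butyl)dimethylsilane
Conditions: TBSCl, imidazole, DMF, rt
Reagents that add atoms: tert-butyldimethylsilyl chloride (TBSCl), CC(C)(C)[Si](C)(C)Cl
Why: Silylation of the phenol through the N-silylimidazolium ion, which makes the aryl bromide compatible with Grignard formation.

Step 8
Reactants: 7 (1S,5S,6R)-6-[4-(tert-butyldimethylsilyloxy)-3-methoxyphenyl]-3,7-dioxabicyclo[3.3.0]octan-2-ol; 9 (4-bromo-2-methoxyphenoxy)(tert-butyl)dimethylsilane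
Product: 12 (R)-[4-(tert-butyldimethylsilyloxy)-3-methoxyphenyl]{(3S,4S,5R)-5-[4-(tert-butyldimethylsilyloxy)-3-methoxyphenyl]-4-(hydroxymethyl)oxolan-3-yl}methanol, via arylmagnesium bromide 10 (not isolated), via ring-opened aldehyde alkoxide 11 (not isolated)
Conditions: 9, Mg, THF, 40 °C (gives 10, 3.5 equiv); then 7, THF, −40 → 0 °C; aq NH4Cl
Reagents that add atoms: none
Why: Aryl Grignard addition to a lactol, in which one equivalent forms the magnesium lactolate that opens to aldehyde 11, whose carbonyl oxygen is held by the neighbouring bromomagnesium alkoxide in a seven-membered chelate on the cis-disubstituted oxolane, so that a second equivalent should deliver the aryl group to the exposed outer face of this chelate (Cram-chelate control) and set the carbinol centre as R.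

Step 9
Reactants: 12 (R)-[4-(tert-butyldimethylsilyloxy)-3-methoxyphenyl]{(3S,4S,5R)-5-[4-(tert-butyldimethylsilyloxy)-3-methoxyphenyl]-4-(hydroxymethyl)oxolan-3-yl}methanol
Product: 13 (R)-(4-hydroxy-3-methoxyphenyl)[(3S,4S,5R)-5-(4-hydroxy-3-methoxyphenyl)-4-(hydroxymethyl)oxolan-3-yl]methanol (target)
Conditions: n-Bu4NF (2.5 equiv), AcOH (2.5 equiv), THF, 0 °C
Reagents that add atoms: none
Why: Fluoride-induced cleavage of the two aryl silyl ethers (formation of the strong Si–F bond), with acetic acid buffering the phenoxides so that neither quinone methide formation nor epimerisation at the benzylic positions should occur.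

**Compound list**

1 | 4-(tert-butyldimethylsilyloxy)-3-methoxybenzaldehyde | COc1cc(C=O)ccc1O[Si](C)(C)C(C)(C)C | starting material
2 | methyl (2Z)-3-[4-(tert-butyldimethylsilyloxy)-3-methoxyphenyl]prop-2-enoate | COC(=O)/C=C\c1ccc(O[Si](C)(C)C(C)(C)C)c(OC)c1 | intermediate
3 | (2Z)-3-[4-(tert-butyldimethylsilyloxy)-3-methoxyphenyl]prop-2-en-1-ol | OC/C=C\c1ccc(O[Si](C)(C)C(C)(C)C)c(OC)c1 | intermediate
4 | (2Z)-3-[4-(tert-butyldimethylsilyloxy)-3-methoxyphenyl]prop-2-en-1-yl diazoacetate | [N-]=[N+]=CC(=O)OC/C=C\c1ccc(O[Si](C)(C)C(C)(C)C)c(OC)c1 | intermediate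
5 | (1R,5S,6R)-6-[4-(tert-butyldimethylsilyloxy)-3-methoxyphenyl]-3-oxabicyclo[3.1.0]hexan-2-one (aryl endo) | O=C1[C@@H]2[C@H](c3ccc(O[Si](C)(C)C(C)(C)C)c(OC)c3)[C@@H]2CO1 | intermediate
6 | (1S,5S,6R)-6-[4-(tert-butyldimethylsilyloxy)-3-methoxyphenyl]-3,7-dioxabicyclo[3.3.0]octan-2-one (cis-fused, aryl exo) | O=C1[C@@H]2CO[C@@H](c3ccc(O[Si](C)(C)C(C)(C)C)c(OC)c3)[C@@H]2CO1 | intermediate
7 | (1S,5S,6R)-6-[4-(tert-butyldimethylsilyloxy)-3-methoxyphenyl]-3,7-dioxabicyclo[3.3.0]octan-2-ol (lactol, both anomers) | OC1[C@@H]2CO[C@@H](c3ccc(O[Si](C)(C)C(C)(C)C)c(OC)c3)[C@@H]2CO1 | intermediate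
8 | 4-bromo-2-methoxyphenol | COc1cc(Br)ccc1O | starting material
9 | (4-bromo-2-methoxyphenoxy)(tert-butyl)dimethylsilane | COc1cc(Br)ccc1O[Si](C)(C)C(C)(C)C | intermediate
10 | [4-(tert-butyldimethylsilyloxy)-3-methoxyphenyl]magnesium bromide | COc1cc([Mg]Br)ccc1O[Si](C)(C)C(C)(C)C | intermediate
11 | bromomagnesium alkoxide of (3S,4S,5R)-5-[4-(tert-butyldimethylsilyloxy)-3-methoxyphenyl]-4-(hydroxymethyl)oxolane-3-carbaldehyde | O=C[C@@H]1CO[C@@H](c2ccc(O[Si](C)(C)C(C)(C)C)c(OC)c2)[C@@H]1CO[Mg]Br | intermediate
12 | (R)-[4-(tert-butyldimethylsilyloxy)-3-methoxyphenyl]{(3S,4S,5R)-5-[4-(tert-butyldimethylsilyloxy)-3-methoxyphenyl]-4-(hydroxymethyl)oxolan-3-yl}methanol | COc1cc([C@H](O)[C@@H]2CO[C@@H](c3ccc(O[Si](C)(C)C(C)(C)C)c(OC)c3)[C@@H]2CO)ccc1O[Si](C)(C)C(C)(C)C | intermediate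
13 | (R)-(4-hydroxy-3-methoxyphenyl)[(3S,4S,5R)-5-(4-hydroxy-3-methoxyphenyl)-4-(hydroxymethyl)oxolan-3-yl]methanol | COc1cc([C@H](O)[C@@H]2CO[C@@H](c3ccc(O)c(OC)c3)[C@@H]2CO)ccc1O | target

**Step count**

Total steps: 9. Longest linear sequence: 8 (steps 1–6, 8, 9; step 7 is a one-step side branch).

**Steps most likely to fail**

Step 5 (Proposed new method). Several processes may go wrong:
- The singly activated cyclopropane may not open under conditions that the arene and formaldehyde tolerate.
- The opened dipole may lose a proton and isomerise to an unsaturated lactone instead of being trapped.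
- The electron-rich arene may be hydroxymethylated.
- The benzylic C–O bond of the product may re-ionise and scramble the aryl-bearing centre.

Fallback (known chemistry; sets out from 3, comes back at 6): the cyclopropane is given the geminal diacceptor pattern for which the aldehyde (3+2) annulation is established, and the extra ester is removed afterwards. Alcohol 3 is acylated with methyl malonyl chloride (pyridine, CH2Cl2, 0 °C) to the mixed malonate F1. Diazo transfer (p-acetamidobenzenesulfonyl azide, Et3N, MeCN) gives the diazomalonate F2. Intramolecular cyclopropanation with the chiral porphyrin complex of divalent cobalt [Co(3,5-DitBu-ChenPhyrin)] (or Cu(MeCN)4PF6 with a bis(oxazoline)) gives the cyclopropane lactone ester F3, aryl endo as in 5. Sn(OTf)2-catalysed annulation with formaldehyde, with inversion at the aryl-bearing carbon, gives the bicyclic lactone ester F4. Krapcho demethoxycarbonylation (LiCl, wet DMSO, 120 °C) then gives 6, since the lactone enolate can be protonated only on the face that keeps the rings cis-fused.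

Step 8. Chelation may be incomplete, so that Felkin-type addition competes and lowers the facial selectivity at the carbinol carbon. The cis aldehyde may also enolise under the basic reagent and epimerise α to the carbonyl.

Fallback (sets out from 6, comes back at 13): the carbinol centre is made by C–H instead of C–C bond formation, under Felkin–Anh instead of chelate control. Lactone 6 is opened with MeNH(OMe)·HCl/AlMe3 (CH2Cl2, 0 °C) to the hydroxy Weinreb amide F5. This is silylated at once (TBSCl, imidazole, DMF) to the silyl ether F6, which can no longer relactonise or chelate. The aryllithium F7 (from 9 and t-BuLi, THF, −78 °C) converts F6 into the aryl ketone F8. LiBH(s-Bu)3 (THF, −78 °C) should deliver hydride anti to the more substituted ring carbon and give the (R)-carbinol F9. n-Bu4NF/AcOH (THF) removes all three silyl groups and gives 13.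

Step 1. The Z geometry may erode, through incomplete kinetic control in the olefination or Z-to-E drift of the electron-rich cinnamyl system. This matters because the E isomer would be carried to the exo-aryl cyclopropane, which a stereospecific opening converts into the wrong epimer at the aryl-bearing carbon.

Fallback (sets out from 9, comes back at 3): the alkene geometry is fixed by syn addition of hydrogen to an alkyne. Sonogashira coupling of 9 with propargyl alcohol (Pd(PhCN)2Cl2, P(t-Bu)3, CuI, i-Pr2NH, dioxane, rt) gives the arylpropargyl alcohol F10. Semihydrogenation (H2, Pd/CaCO3/Pb(OAc)2, quinoline, EtOAc) gives 3.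

**Further compounds**

F1 | step 5 | methyl (2Z)-3-[4-(tert-butyldimethylsilyloxy)-3-methoxyphenyl]prop-2-en-1-yl propanedioate | COC(=O)CC(=O)OC/C=C\c1ccc(O[Si](C)(C)C(C)(C)C)c(OC)c1
F2 | step 5 | methyl (2Z)-3-[4-(tert-butyldimethylsilyloxy)-3-methoxyphenyl]prop-2-en-1-yl 2-diazopropanedioate | COC(=O)C(=[N+]=[N-])C(=O)OC/C=C\c1ccc(O[Si](C)(C)C(C)(C)C)c(OC)c1
F3 | step 5 | methyl (1R,5S,6S)-6-[4-(tert-butyldimethylsilyloxy)-3-methoxyphenyl]-2-oxo-3-oxabicyclo[3.1.0]hexane-1-carboxylate (aryl endo) | O=C1[C@]2(C(=O)OC)[C@H](c3ccc(O[Si](C)(C)C(C)(C)C)c(OC)c3)[C@@H]2CO1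
F4 | step 5 | methyl (1S,5S,6R)-6-[4-(tert-butyldimethylsilyloxy)-3-methoxyphenyl]-2-oxo-3,7-dioxabicyclo[3.3.0]octane-1-carboxylate (cis-fused, aryl exo) | O=C1[C@]2(C(=O)OC)CO[C@@H](c3ccc(O[Si](C)(C)C(C)(C)C)c(OC)c3)[C@@H]2CO1
F5 | step 8 | (3S,4S,5R)-5-[4-(tert-butyldimethylsilyloxy)-3-methoxyphenyl]-4-(hydroxymethyl)-N-methoxy-N-methyloxolane-3-carboxamide | CON(C)C(=O)[C@@H]1CO[C@@H](c2ccc(O[Si](C)(C)C(C)(C)C)c(OC)c2)[C@@H]1CO
F6 | step 8 | (3S,4S,5R)-5-[4-(tert-butyldimethylsilyloxy)-3-methoxyphenyl]-4-[(tert-butyldimethylsilyloxy)methyl]-N-methoxy-N-methyloxolane-3-carboxamide | CON(C)C(=O)[C@@H]1CO[C@@H](c2ccc(O[Si](C)(C)C(C)(C)C)c(OC)c2)[C@@H]1CO[Si](C)(C)C(C)(C)C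
F7 | step 8 | [4-(tert-butyldimethylsilyloxy)-3-methoxyphenyl]lithium | [Li]c1ccc(O[Si](C)(C)C(C)(C)C)c(OC)c1
F8 | step 8 | [4-(tert-butyldimethylsilyloxy)-3-methoxyphenyl]{(3S,4S,5R)-5-[4-(tert-butyldimethylsilyloxy)-3-methoxyphenyl]-4-[(tert-butyldimethylsilyloxy)methyl]oxolan-3-yl}methanone | COc1cc(C(=O)[C@@H]2CO[C@@H](c3ccc(O[Si](C)(C)C(C)(C)C)c(OC)c3)[C@@H]2CO[Si](C)(C)C(C)(C)C)ccc1O[Si](C)(C)C(C)(C)C
F9 | step 8 | (R)-[4-(tert-butyldimethylsilyloxy)-3-methoxyphenyl]{(3S,4S,5R)-5-[4-(tert-butyldimethylsilyloxy)-3-methoxyphenyl]-4-[(tert-butyldimethylsilyloxy)methyl]oxolan-3-yl}methanol | COc1cc([C@H](O)[C@@H]2CO[C@@H](c3ccc(O[Si](C)(C)C(C)(C)C)c(OC)c3)[C@@H]2CO[Si](C)(C)C(C)(C)C)ccc1O[Si](C)(C)C(C)(C)C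
F10 | step 1 | 3-[4-(tert-butyldimethylsilyloxy)-3-methoxyphenyl]prop-2-yn-1-ol | OCC#Cc1ccc(O[Si](C)(C)C(C)(C)C)c(OC)c1
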